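The route rests on forming C8a–C3a and C8a–C8 in one operation (hydroazulene numbering: ring A C1, C2, C3, C3a, C8a; ring B C3a, C4–C8, C8a). Deleting C8a from ring B leaves six carbons (C3a, C4, C5, C6, C7, C8) with the substitution pattern of a cresol, oxygen at C4 and methyl at C6, so they are bought as an arene and the methyl-bearing C8a is inserted into its C3a–C8 bond. A carbenoid cycloaddition with ring expansion thereby closes ring A, creates ring B and sets quaternary C8a under control of C3. The precursor is an α-methyl diazo ketone tethered to an enantioenriched tertiary benzylic silyl ether on a 2-methoxy-4-methylphenyl ring.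

Key step: step 9

Remark 1: the target as drawn is (3R,3aS,4R,8aR); H–C3a is trans to the C8a methyl, and O3, the C4 ester oxygen and the C8a methyl lie on one face.
Remark 2: the (S,S)-silane 5 is assumed to deliver the (R)-carbinol 7; if a pilot run shows the opposite sense of induction, its (R,R)-antipode is used and nothing else changes.
Remark 3: the carbinol carbon C1 (18 to 22), the secondary carbinol of 12 and the methine between the carbonyls of 14 are epimer mixtures of no consequence and are left unspecified in the SMILES.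

Step 1
Reactants: 1 m-cresol; 2 isobutyryl chloride
Product: 4 1-(2-hydroxy-4-methylphenyl)-2-methylpropan-1-one, via 3-methylphenyl 2-methylpropanoate 3 (not isolated)
Conditions: neat, 60 °C; then AlCl3 (1.5 equiv), 140 °C; ice/aq. HCl
Reagents that add atoms: none
Why: O-acylation followed by ortho-Fries rearrangement; at high temperature the aluminium-bound phenoxide takes the acyl group at the chelating ortho position, and of the two ortho sites the one para to the methyl group is the less hindered.

Step 2
Reactants: 4 hydroxy ketone; 5 (S,S)-allylchlorosilane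
Product: 7 (R)-2-(3-hydroxy-2-methylhex-5-en-3-yl)-5-methylphenol, via silicon-bound adduct 6 (not isolated)
Conditions: 5 (1.5 equiv), toluene, 40 °C; then 1 M HCl/EtOAc, 0 °C, short contact
Reagents that add atoms: none
Why: phenol-directed enantioselective allylsilylation, a reaction type known for hindered 2'-hydroxyaryl alkyl ketones: the phenol displaces chloride on the strained, Lewis-acidic silane and the allyl group is passed to the silicon-bound ketone through a chair-like six-membered transition state, the C2-symmetric diamine choosing the carbonyl face that gives the (R)-carbinol (C3 of the target).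

Step 3
Reactants: 7 phenol diol
Product: 8 (R)-3-(2-methoxy-4-methylphenyl)-2-methylhex-5-en-3-ol
Conditions: MeI, K2CO3, acetone, 40 °C
Reagents that add atoms: iodomethane, CI
Why: Williamson ether synthesis; K2CO3 deprotonates only the phenol, so the tertiary alcohol and its stereocentre are untouched.

Step 4
Reactants: 8 tertiary alcohol
Product: 9 (R)-tert-butyl{[3-(2-methoxy-4-methylphenyl)-2-methylhex-5-en-3-yl]oxy}dimethylsilane
Conditions: TBSOTf, 2,6-lutidine, CH2Cl2, 0 → 23 °C
Reagents that add atoms: tert-butyldimethylsilyl trifluoromethanesulfonate, CC(C)(C)[Si](C)(C)OS(=O)(=O)C(F)(F)F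
Why: silyl triflate/2,6-lutidine silylation of a hindered tertiary alcohol; the bulky tert-butyldimethylsilyl group is chosen over a small silyl group because it resists migration and acid in steps 6 to 15 and leaves O3 too hindered and too weakly basic to trap the carbenoid of step 9.

Step 5
Reactants: 9 silyl ether
Product: 11 (R)-3-(tert-butyldimethylsilyloxy)-3-(2-methoxy-4-methylphenyl)-4-methylpentanal, via ozonide 10 (not isolated)
Conditions: O3, CH2Cl2, −78 °C (indicator dye end point); then PPh3, −78 → 23 °C
Reagents that add atoms: ozone, [O-][O+]=O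
Why: ozonolysis with reductive work-up; the terminal alkene reacts far faster than the anisole ring, and the silyl ether prevents retro-aldol cleavage of the β-oxygenated aldehyde.

Step 6
Reactants: 11 aldehyde
Product: 12 (5R)-5-(tert-butyldimethylsilyloxy)-5-(2-methoxy-4-methylphenyl)-6-methylheptan-3-ol
Conditions: EtMgBr, Et2O, −78 °C; then H2O
Reagents that add atoms: ethylmagnesium bromide, CC[Mg]Br
Why: Grignard 1,2-addition to the aldehyde; the new carbinol forms as an epimer mixture that is erased in step 7.

Step 7
Reactants: 12 secondary alcohol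
Product: 13 (R)-5-(tert-butyldimethylsilyloxy)-5-(2-methoxy-4-methylphenyl)-6-methylheptan-3-one
Conditions: Dess–Martin periodinane, CH2Cl2, 0 → 23 °C
Reagents that add atoms: none
Why: Dess–Martin oxidation of the secondary alcohol under mild conditions that leave the silyl ether and the electron-rich arene alone.

Step 8
Reactants: 13 ethyl ketone
Product: 15 (R)-2-diazo-5-(tert-butyldimethylsilyloxy)-5-(2-methoxy-4-methylphenyl)-6-methylheptan-3-one, via trifluoroacetyl diketone 14 (not isolated)
Conditions: LiN(SiMe3)2, THF, −78 °C; CF3CO2CH2CF3; aq. HCl; then MsN3, Et3N, H2O (1 equiv), MeCN, 23 °C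
Reagents that add atoms: methanesulfonyl azide, CS(=O)(=O)N=[N+]=[N-]; 2,2,2-trifluoroethyl trifluoroacetate, O=C(OCC(F)(F)F)C(F)(F)F (its CF3CO group is carried only by 14)
Why: kinetic enolisation occurs on the ethyl side because the other α-CH2 is neopentylic, Claisen trifluoroacetylation activates that carbon, and Regitz-type deacylative diazo transfer then gives the α-methyl diazo ketone with loss of the trifluoroacetyl group.

Step 9
Reactants: 15 diazo ketone
Product: 17 (3R,8aR)-3-(tert-butyldimethylsilyloxy)-4-methoxy-6,8a-dimethyl-3-(propan-2-yl)-3,8a-dihydroazulen-1(2H)-one, via norcaradiene 16 (not isolated)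
Conditions: Rh2(O2CCF3)4 (1 mol %), CH2Cl2, 23 °C, slow addition of 15
Reagents that add atoms: none
Why: Rh2(O2CCF3)4 expels N2 from 15 to give an electrophilic divalent-rhodium carbenoid at C8a, which cyclopropanates the arene bond C3a–C8 (norcaradiene 16), and 16 opens by thermal disrotatory six-electron electrocyclic cleavage of C3a–C8 to the cycloheptatriene 17; the closest known reaction is the intramolecular Büchner reaction of 1-diazo-4-arylbutan-2-ones, α-methyl cases included. Ring A closes by carbenoid addition through the five-atom tether C3a–C3–C2–C1–C8a (C1 exo and the methyl endo on the cyclopropane), and ring B arises by one-carbon expansion of the benzene ring. The only new stereocentre, C8a, is set by C3: the C2 arm must stand perpendicular to the arene, the silyloxy group then lies beside the methoxy group and the bulkier isopropyl group beside H–C8, and the C3 substituent on the methoxy side ends up cis to the C8a methyl. Chemoselectivity (arene addition rather than insertion into the isopropyl C–H, attack by O3 or 1,2-hydride shift) rests on the perfluorocarboxylate ligands, the electron-rich arene and the hindered silyl ether oxygen. Regioselectivity (C3a–C8, not C3a–C4) rests on the methoxy group, which makes the alternative bond fully substituted, and facial selectivity on minimised allylic strain between the C3 substituents and the methoxy group.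

Step 10
Reactants: 17 trienone
Product: 18 (3R,8aR)-3-(tert-butyldimethylsilyloxy)-4-methoxy-6,8a-dimethyl-3-(propan-2-yl)-1,2,3,8a-tetrahydroazulen-1-ol
Conditions: NaBH4, MeOH/THF, 0 °C
Reagents that add atoms: none
Why: borohydride 1,2-reduction of the only free carbonyl group (C4 is still masked as the enol ether); removing the C1 ketone now keeps it out of ketyl coupling or a Dowd–Beckwith-type acyl shift in step 12, and the C1 configuration does not matter.

Step 11
Reactants: 18 trienol ether
Product: 19 (3R,3aR,8aR)-3-(tert-butyldimethylsilyloxy)-1-hydroxy-6,8a-dimethyl-3-(propan-2-yl)-1,2,3,3a-tetrahydroazulen-4(8aH)-one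
Conditions: (CO2H)2, THF/H2O, 0 → 23 °C
Reagents that add atoms: water, O
Why: enol ether hydrolysis by rate-limiting C-protonation of the electron-rich dienol ether at C3a, expected on the face away from the C8a methyl and the C3 silyloxy group, then loss of methanol from the hemiketal; this gives the conjugated dienone with H–C3a trans to the angular methyl, which is also the isomer that avoids eclipsing C4 with the isopropyl group.

Step 12
Reactants: 19 hydroxy dienone
Product: 21 (3R,3aR,8aR)-3-(tert-butyldimethylsilyloxy)-1-hydroxy-6,8a-dimethyl-3-(propan-2-yl)-1,2,3,3a,8,8a-hexahydroazulen-4(5H)-one, via dilithium dienolate 20 (not isolated)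
Conditions: Li (2.2 equiv), NH3/THF, −78 °C; then solid NH4Cl
Reagents that add atoms: none
Why: dissolving-metal (Birch-type) reduction of a 2,4-dienone: two electrons and protonation at the δ-carbon C8 (the C1 hydroxyl is the proton source) give the extended dienolate 20, and kinetic α-protonation at C5 on quenching leaves the C6=C7 bond out of conjugation, as in the known conversion of steroidal 4,6-dien-3-ones into 5-en-3-ones; C3a is not touched.

Step 13
Reactants: 21 hydroxy enone
Product: 22 O-phenyl thionocarbonate of 21 at O1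
Conditions: PhOC(S)Cl, pyridine, DMAP (cat.), CH2Cl2, 0 → 23 °C
Reagents that add atoms: O-phenyl chlorothionoformate, S=C(Cl)Oc1ccccc1
Why: thioacylation of the neopentylic C1 alcohol for Barton–McCombie deoxygenation, done with pyridine as the only stoichiometric base so that the β,γ-unsaturated ketone is not drawn into conjugation; O3 is silylated and cannot compete.

Step 14
Reactants: 22 thionocarbonate
Product: 23 (3R,3aR,8aR)-3-(tert-butyldimethylsilyloxy)-6,8a-dimethyl-3-(propan-2-yl)-1,2,3,3a,8,8a-hexahydroazulen-4(5H)-one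
Conditions: Bu3SnH, AIBN, toluene, 100 °C
Reagents that add atoms: none
Why: Barton–McCombie radical deoxygenation; the secondary C1 radical is reduced by Bu3SnH, and because C3a=C4 and C7=C8 are already gone it has no homoallylic double bond to cyclise onto.

Step 15
Reactants: 23 ketone
Product: 24 (3R,3aS,4R,8aR)-3-(tert-butyldimethylsilyloxy)-6,8a-dimethyl-3-(propan-2-yl)-1,2,3,3a,4,5,8,8a-octahydroazulen-4-ol
Conditions: NaBH4, CeCl3·7H2O, MeOH, −78 → −20 °C
Reagents that add atoms: none
Why: Luche reduction; hydride attacks C4 from the face of H–C3a, away from the 1,3-related angular methyl and the C3 silyloxy group (the usual outcome for a ketone next to a ring fusion that carries such a methyl), which sets (4R) with the C4 oxygen cis to O3, and the cold, non-basic medium keeps the C6=C7 bond in place.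

Step 16
Reactants: 24 silyl ether alcohol
Product: 25 (3R,3aS,4R,8aR)-6,8a-dimethyl-3-(propan-2-yl)-1,2,3,3a,4,5,8,8a-octahydroazulene-3,4-diol
Conditions: Bu4NF, THF, 60 °C
Reagents that add atoms: none
Why: fluoride desilylation of the hindered tertiary silyl ether, helped by the neighbouring cis C4 hydroxyl; no stereocentre is involved and no base-sensitive group remains.

Step 17
Reactants: 25 diol; 26 4-acetoxybenzoic acid
Product: 27 (3R,3aS,4R,8aR)-3-hydroxy-6,8a-dimethyl-3-(propan-2-yl)-1,2,3,3a,4,5,8,8a-octahydroazulen-4-yl 4-acetoxybenzoate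
Conditions: DCC, DMAP, CH2Cl2, 23 °C
Reagents that add atoms: none
Why: Steglich esterification; the secondary C4 hydroxyl is acylated while the hindered tertiary C3 hydroxyl does not react.

Step 18
Reactants: 27 acetate
Product: 28 target, (3R,3aS,4R,8aR)-3-hydroxy-6,8a-dimethyl-3-(propan-2-yl)-1,2,3,3a,4,5,8,8a-octahydroazulen-4-yl 4-hydroxybenzoate
Conditions: K2CO3 (0.2 equiv), MeOH, 0 °C
Reagents that add atoms: none
Why: base-catalysed methanolysis cleaves the aryl acetate much faster than the hindered secondary benzoate, which is further deactivated once the phenoxide has formed.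

Compound list
1 | m-cresol (3-methylphenol) | Cc1cccc(O)c1 | starting material
2 | isobutyryl chloride (2-methylpropanoyl chloride) | CC(C)C(Cl)=O | starting material
3 | 3-methylphenyl 2-methylpropanoate | CC(C)C(=O)Oc1cccc(C)c1 | intermediate (not isolated)
4 | 1-(2-hydroxy-4-methylphenyl)-2-methylpropan-1-one | CC(C)C(=O)c1ccc(C)cc1O | intermediate
5 | (3aS,7aS)-2-allyl-1,3-bis(4-bromobenzyl)-2-chlorooctahydro-1H-1,3,2-benzodiazasilole, the strained allylchlorosilane of (S,S)-N,N'-bis(4-bromobenzyl)cyclohexane-1,2-diamine (commercial reagent; otherwise one step from allyltrichlorosilane and the diamine) | C=CC[Si]1(Cl)N(Cc2ccc(Br)cc2)[C@H]2CCCC[C@@H]2N1Cc1ccc(Br)cc1 | starting material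
6 | silicon-bound adduct: spiro silane whose silicon carries the aryl oxygen and the new (R)-tertiary alkoxide oxygen (six-membered 1,3-dioxa-2-sila ring fused to the arene) and both diamine nitrogens | C=CC[C@]1(C(C)C)O[Si]2(Oc3cc(C)ccc13)N(Cc4ccc(Br)cc4)[C@H]5CCCC[C@@H]5N2Cc6ccc(Br)cc6 | intermediate (not isolated)
7 | (R)-2-(3-hydroxy-2-methylhex-5-en-3-yl)-5-methylphenol | Oc1cc(C)ccc1[C@](O)(C(C)C)CC=C | intermediate
8 | (R)-3-(2-methoxy-4-methylphenyl)-2-methylhex-5-en-3-ol | COc1cc(C)ccc1[C@](O)(C(C)C)CC=C | intermediate
9 | (R)-tert-butyl{[3-(2-methoxy-4-methylphenyl)-2-methylhex-5-en-3-yl]oxy}dimethylsilane | COc1cc(C)ccc1[C@](O[Si](C)(C)C(C)(C)C)(C(C)C)CC=C | intermediate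
10 | ozonide (3-substituted 1,2,4-trioxolane) of 9 | COc1cc(C)ccc1[C@](O[Si](C)(C)C(C)(C)C)(C(C)C)CC1OCOO1 | intermediate (not isolated)
11 | (R)-3-(tert-butyldimethylsilyloxy)-3-(2-methoxy-4-methylphenyl)-4-methylpentanal | COc1cc(C)ccc1[C@](O[Si](C)(C)C(C)(C)C)(C(C)C)CC=O | intermediate
12 | (5R)-5-(tert-butyldimethylsilyloxy)-5-(2-methoxy-4-methylphenyl)-6-methylheptan-3-ol (C3 epimers) | COc1cc(C)ccc1[C@](O[Si](C)(C)C(C)(C)C)(C(C)C)CC(O)CC | intermediate
13 | (R)-5-(tert-butyldimethylsilyloxy)-5-(2-methoxy-4-methylphenyl)-6-methylheptan-3-one | COc1cc(C)ccc1[C@](O[Si](C)(C)C(C)(C)C)(C(C)C)CC(=O)CC | intermediate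
14 | (6R)-6-(tert-butyldimethylsilyloxy)-1,1,1-trifluoro-6-(2-methoxy-4-methylphenyl)-3,7-dimethyloctane-2,4-dione (drawn as the diketone; C3 epimers) | COc1cc(C)ccc1[C@](O[Si](C)(C)C(C)(C)C)(C(C)C)CC(=O)C(C)C(=O)C(F)(F)F | intermediate (not isolated)
15 | (R)-2-diazo-5-(tert-butyldimethylsilyloxy)-5-(2-methoxy-4-methylphenyl)-6-methylheptan-3-one | COc1cc(C)ccc1[C@](O[Si](C)(C)C(C)(C)C)(C(C)C)CC(=O)C(C)=[N+]=[N-] | intermediate
16 | norcaradiene valence isomer of 17: cyclopropane C3a–C8–C8a, diene C4=C5–C6=C7, C8a methyl endo over the diene, C1 ketone exo | COC1=CC(C)=C[C@@H]2[C@@]3(C)C(=O)C[C@@](O[Si](C)(C)C(C)(C)C)(C(C)C)[C@@]123 | intermediate (not isolated)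
17 | (3R,8aR)-3-(tert-butyldimethylsilyloxy)-4-methoxy-6,8a-dimethyl-3-(propan-2-yl)-3,8a-dihydroazulen-1(2H)-one (C8a methyl cis to O3) | CC1=CC(OC)=C2[C@](O[Si](C)(C)C(C)(C)C)(C(C)C)CC(=O)[C@]2(C)C=C1 | intermediate
18 | (3R,8aR)-3-(tert-butyldimethylsilyloxy)-4-methoxy-6,8a-dimethyl-3-(propan-2-yl)-1,2,3,8a-tetrahydroazulen-1-ol (C1 epimers) | CC1=CC(OC)=C2[C@](O[Si](C)(C)C(C)(C)C)(C(C)C)CC(O)[C@]2(C)C=C1 | intermediate
19 | (3R,3aR,8aR)-3-(tert-butyldimethylsilyloxy)-1-hydroxy-6,8a-dimethyl-3-(propan-2-yl)-1,2,3,3a-tetrahydroazulen-4(8aH)-one (H–C3a trans to the C8a methyl; C1 epimers) | CC1=CC(=O)[C@H]2[C@](O[Si](C)(C)C(C)(C)C)(C(C)C)CC(O)[C@]2(C)C=C1 | intermediate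
20 | dilithium salt of the C1 alkoxide and the C4 dienolate (C4=C5, C6=C7) | [Li+].[Li+].CC1=CC[C@@]2(C)C([O-])C[C@@](O[Si](C)(C)C(C)(C)C)(C(C)C)[C@@H]2C([O-])=C1 | intermediate (not isolated)
21 | (3R,3aR,8aR)-3-(tert-butyldimethylsilyloxy)-1-hydroxy-6,8a-dimethyl-3-(propan-2-yl)-1,2,3,3a,8,8a-hexahydroazulen-4(5H)-one (C1 epimers) | CC1=CC[C@@]2(C)C(O)C[C@@](O[Si](C)(C)C(C)(C)C)(C(C)C)[C@@H]2C(=O)C1 | intermediate
22 | O-phenyl thionocarbonate of 21 at O1 (C1 epimers) | CC1=CC[C@@]2(C)C(OC(=S)Oc3ccccc3)C[C@@](O[Si](C)(C)C(C)(C)C)(C(C)C)[C@@H]2C(=O)C1 | intermediate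
23 | (3R,3aR,8aR)-3-(tert-butyldimethylsilyloxy)-6,8a-dimethyl-3-(propan-2-yl)-1,2,3,3a,8,8a-hexahydroazulen-4(5H)-one | CC1=CC[C@@]2(C)CC[C@@](O[Si](C)(C)C(C)(C)C)(C(C)C)[C@@H]2C(=O)C1 | intermediate
24 | (3R,3aS,4R,8aR)-3-(tert-butyldimethylsilyloxy)-6,8a-dimethyl-3-(propan-2-yl)-1,2,3,3a,4,5,8,8a-octahydroazulen-4-ol | CC1=CC[C@@]2(C)CC[C@@](O[Si](C)(C)C(C)(C)C)(C(C)C)[C@@H]2[C@H](O)C1 | intermediate
25 | (3R,3aS,4R,8aR)-6,8a-dimethyl-3-(propan-2-yl)-1,2,3,3a,4,5,8,8a-octahydroazulene-3,4-diol | CC1=CC[C@@]2(C)CC[C@@](O)(C(C)C)[C@@H]2[C@H](O)C1 | intermediate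
26 | 4-acetoxybenzoic acid | CC(=O)Oc1ccc(cc1)C(O)=O | starting material
27 | (3R,3aS,4R,8aR)-3-hydroxy-6,8a-dimethyl-3-(propan-2-yl)-1,2,3,3a,4,5,8,8a-octahydroazulen-4-yl 4-acetoxybenzoate | CC1=CC[C@@]2(C)CC[C@@](O)(C(C)C)[C@@H]2[C@H](OC(=O)c2ccc(OC(C)=O)cc2)C1 | intermediate
28 | (3R,3aS,4R,8aR)-3-hydroxy-6,8a-dimethyl-3-(propan-2-yl)-1,2,3,3a,4,5,8,8a-octahydroazulen-4-yl 4-hydroxybenzoate | CC1=CC[C@@]2(C)CC[C@@](O)(C(C)C)[C@@H]2[C@H](OC(=O)c2ccc(O)cc2)C1 | target

Total step count: 18. Longest linear sequence: 18 steps (1 to 28); 5 and 26 are bought.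

Steps most likely to fail

Step 9. The carbenoid may be diverted before it reaches the arene (attack by O3, insertion into the isopropyl C–H, 1,2-hydride shift from the methyl group), or it may add to the other arene face and give the C8a epimer. The fallback moves face and chemoselection from the substrate to the catalyst. It sets out from 15 and uses a cationic monovalent-copper carbene bound to a C2-symmetric bis(oxazoline): Cu(MeCN)4PF6, 2,2'-(propane-2,2-diyl)bis(4-phenyl-4,5-dihydrooxazole) in the antipode matched to C3, NaB[3,5-(CF3)2C6H3]4, CH2Cl2, 40 °C. This is a known enantioselective intramolecular Büchner system for α-methyl diazo ketones and it prefers arene addition over C–H insertion. It comes back at 17 and makes no compound outside the list (F0).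

Step 12. The dissolving-metal step may over-reduce the C4 carbonyl once it is set free on quenching, or the dienolate may be protonated at C7 and give the conjugated C5=C6 enone. The fallback drops electron transfer for a neutral catalytic 1,4-hydrogenation. It sets out from 19, whose cisoid C5=C6–C7=C8 diene takes up H2 at C5 and C8 with (η6-naphthalene)Cr(CO)3 (cat.), H2 (50 atm), THF, 45 °C, the known way from 2,4-dienoates to (Z)-3-enoates. This leaves the C6=C7 bond and comes back at 21 with no compound outside the list (F0).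

Step 11. C3a may be protonated from the face of the C8a methyl, giving the cis-fused ketone, because the two faces differ only modestly. The fallback replaces kinetic protonation by thermodynamic control. It sets out from 18: the cis-fused (3R,3aS,8aR)-3-(tert-butyldimethylsilyloxy)-1-hydroxy-6,8a-dimethyl-3-(propan-2-yl)-1,2,3,3a-tetrahydroazulen-4(8aH)-one F1 is separated and equilibrated through the C4 enol with TsOH·H2O (cat.) in CH2Cl2 at 23 °C. C3a is the only stereocentre of the dienone that can enolise, and the tert-butyldimethylsilyl ether tolerates the acid. The trans-fused isomer should prevail because it avoids eclipsing C4 with the isopropyl group. The fallback comes back at 19.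

Further compounds
F0 | step 9 | none | none
F1 | step 11 | (3R,3aS,8aR)-3-(tert-butyldimethylsilyloxy)-1-hydroxy-6,8a-dimethyl-3-(propan-2-yl)-1,2,3,3a-tetrahydroazulen-4(8aH)-one (cis-fused C3a epimer of 19) | CC1=CC(=O)[C@@H]2[C@](O[Si](C)(C)C(C)(C)C)(C(C)C)CC(O)[C@]2(C)C=C1
F0 | step 12 | none | none
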